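In the spring run 63.2% of the starting material was still there at 20.0 h, and the meeting began from that leftover. The reagent charge allows target up to 50.0% of the starting material, yet the spring readings of target had stood near 36.5% since 3.00 h.

| flask | starting material | reagent | second substrate | free catalyst | remark | time |
|---|---|---|---|---|---|---|
| spring | 0.050 M (fed, over 1.0 h) | 0.025 M | 0.050 M | 0.74 mM | run made earlier |  |
| autumn | 0.050 M (fed, over 1.0 h) | 0.025 M | 0.050 M | 1.7 mM | run made earlier |  |
| flask | 0.050 M (fed, over 1.0 h) | 0.0250 M | 0.0500 M | 1.1 mM |  | 30 h |

| run | time / h | starting material / % | target / % |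
|---|---|---|---|
| spring | 1.33 | 66.6 | 33.5 |
| spring | 2.00 | 63.4 | 36.5 |
| spring | 3.00 | 63.3 | 36.9 |
| spring | 5.00 | 63.3 | 37.0 |
| spring | 8.00 | 63.4 | 36.6 |
| spring | 12.0 | 62.6 | 36.5 |
| spring | 20.0 | 63.2 | 36.5 |
| autumn | 2.50 | 57.8 | 42.1 |
| autumn | 5.00 | 57.6 | 43.0 |
| autumn | 8.00 | 58.2 | 41.9 |
| autumn | 10.0 | 57.3 | 42.7 |
| autumn | 12.0 | 57.8 | 41.9 |
| autumn | 15.0 | 57.3 | 42.7 |
| autumn | 20.0 | 57.4 | 41.9 |

(standard deviation of a reading: 0.3 percentage points)

1. conversion of starting material at 30 h
2. amount of target at 30 h, in percent of the starting material charged

The first speaker proposed to count turnovers: target made per catalyst charged, the turnover number. At 20.0 h the spring run shows 24.7 turnovers, and the autumn run shows 12.3. The second speaker objected that the autumn run, with more catalyst, gave fewer turnovers, so the count is no constant of the catalyst. The third replied that the reagent per catalyst is also smaller in the autumn run, 14.7 against 33.8, and that the new flask, with 1.1 mM of free catalyst, should fall between the two counts.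

My own reckoning in these minutes laid a power law through both counts, each read with a scatter of 0.3 percentage points on its target. At 1.1 mM of free catalyst it gives the expected turnovers of the flask, 17.7, which means 39.0% target.

The forecast, made from the same two runs, stood slightly higher, at 39.7% conversion and 39.7% target, and its ground was this: “The plateau depends on catalyst loading, which suggests the catalyst dies quickly rather than the reaction reaching equilibrium.”

The flask gives 40.3% conversion and 40.3% target at 30 h.

    second substrate + reagent + free catalyst → free catalyst + second product (k = 7700 M⁻² h⁻¹)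
    second substrate ⇌ dormant form (K = 0.810, k = 6.20 h⁻¹)
    starting material + reagent + free catalyst → free catalyst + target (k = 3.10 × 10⁵ M⁻² h⁻¹)
    free catalyst → spent catalyst (k = 2.10 h⁻¹)

Counted the same way, the flask made 18.3 turnovers against the 17.7 reckoned, out of 22.7 that its reagent charge allows. Its free catalyst stood at 12.2% at 1.00 h and at 0% at 15.0 h. The neighbouring flask, charged with 0.10 M of reagent and otherwise the same, reaches 90.6% target, which is 41.2 turnovers, more than the 17.7, out of 45.5 that its starting material allows. At 30 h that neighbouring flask keeps 46% of its reagent and 9.4% of its starting material.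

The runs are simulated with made-up constants.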